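Take the last reading of each earlier run and divide the over-reaction product by the side product; I called that the split, the selectivity between the two.

| flask | substrate | remark | time |
|---|---|---|---|
| eta | 0.070 M | run made earlier |  |
| gamma | 0.11 M | run made earlier |  |
| west | 0.050 M |  | 8.0 h |
| east | 0.050 M |  | 4.0 h |

| run | time / h | side product / % | target / % | over-reaction product / % | substrate / % |
|---|---|---|---|---|---|
| eta | 0.667 | 4.7 | 20.9 | 2.3 | 67.7 |
| eta | 1.33 | 13.1 | 24.8 | 10.9 | 52.9 |
| eta | 2.00 | 19.9 | 22.4 | 16.1 | 42.8 |
| eta | 2.50 | 20.3 | 20.1 | 20.7 | 38.9 |
| eta | 3.00 | 23.4 | 15.8 | 24.6 | 35.5 |
| eta | 4.00 | 26.7 | 13.6 | 27.6 | 30.0 |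
| gamma | 0.333 | 2.6 | 19.8 | 0 | 74.5 |
| gamma | 0.500 | 5.5 | 23.3 | 3.3 | 65.6 |
| gamma | 0.833 | 13.6 | 26.5 | 6.1 | 52.9 |
| gamma | 1.33 | 19.2 | 27.2 | 11.0 | 39.6 |
| gamma | 2.50 | 29.9 | 16.9 | 22.9 | 28.4 |
| gamma | 4.00 | 36.6 | 13.8 | 30.6 | 19.3 |

(standard deviation of a reading: 1 percentage point)

- a species is counted by the substrate in it: one target or over-reaction product counts as two
- a species is counted by the substrate in it: one side product counts as three
- the analysis behind the earlier runs scatters by 1 percentage point, standard deviation

- which of these there is most of at the end, counted by the substrate in it, west (over-reaction product / substrate / side product / target)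
- which of these there is most of at the end, counted by the substrate in it, east (over-reaction product / substrate / side product / target)
- final amount of the leader among these, as a percentage of the substrate charged, in west
- final amount of the leader among these, as a percentage of the substrate charged, in east

The split was 1.03 in eta and 0.836 in gamma, lower at the stronger charge. Target stood above the other two products at the first reading of each run, and those two grew after it, so I took both as made from target: over-reaction product by a step of target on its own, side product by a step that also takes a substrate, as its count suggests. On that picture, the ratio of the two gains at any moment, times the substrate concentration at that moment, stays constant.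

Substrate falls during a run, so I replaced its curve with one mean, the charge times the square root of the fraction left at the end. That gave 0.0383 M for eta and 0.0483 M for gamma. The mean is rough: for eta it stands at 54.8% of the charge, higher than the reading of 42.8% at 2.00 h. Even so, split times mean came to 0.0396 M from eta and 0.0404 M from gamma. I kept 0.0400 M as the crossover concentration, the substrate concentration at which the two products gain equally as counted.

The forecast named over-reaction product at 42% in west and substrate at 36% in east, holding that “Dilution favours the first-order step”. Putting its east substrate through my mean gave 0.0300 M, below the crossover, and so a split of 1.33. Its own stepping had over-reaction product at 26 against side product at 23 in east, a smaller split than mine, and on that point we differed. West runs longer on the same charge, so I expected less substrate there and a larger split.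

What ran in the flasks was this:

    2 substrate ⇌ target (K = 28.0 M⁻¹, k = 0.00130 M⁻¹ s⁻¹)
    target → over-reaction product (k = 1.10 × 10⁻⁴ s⁻¹)
    substrate + target → side product (k = 0.00190 M⁻¹ s⁻¹)
    target ⇌ isomer of the product (K = 0.160, k = 2.50 × 10⁻⁶ s⁻¹)

West ended with over-reaction product leading at 42.5% and east with substrate at 37.6%, the leaders the forecast had named. West's split was 1.63, and the crossover over west's own mean of 0.0248 M gives 1.61. At 8.00 h in west, target went to over-reaction product at 4.7 times its rate to side product, the faster path. A neighbour of west charged with 0.013 M kept 56.4% substrate, so the crossover gives 4.10, and that flask held 28.6% over-reaction product against 6.95% side product, a split of 4.12.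

The data are simulated with constants of no real substance; scatter was added.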